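**Plan**

- Retrosynthesis: the butyrolactone is cut at the bond between ring carbon C4 and the benzylic CH2 on C5 of the dihydrobenzofuran, and at the bond between C3 and the CH2 on ring B. This leaves a dihydrobenzofuran dithiane (fragment A), a benzylic bromide carrying the diarylpropanediol (fragment B) and a four-carbon butenolide.
- Enabling feature: lactone C4 is β to the lactone C2=O, so at the butenolide oxidation level it is a Michael acceptor and C3 then becomes an enolate carbon. The benzylic CH2, raised to the aldehyde level as a 1,3-dithiane, becomes a nucleophile. Lactone C5, raised to an acetal carrying (+)-menthyloxy, controls the face. The two sulfur atoms and the menthyloxy group are taken out after the union.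
- Fragments A and B both come from one (1S,2S)-1,2-diaryl-1,3-diol made by an auxiliary-controlled anti-aldol reaction. Acid closes the dihydrofuran ring of fragment A (O1–C2 bond, trans); acetonide formation and bromination give fragment B.
- Forward order: arylacetic acid, anti-aldol, common diol, fragments A and B; butenolide from furfural; one-pot three-component union; desulfurisation, acetal-to-lactone reduction, deprotection.
- Stereochemistry: (S)-4-benzyl-2-oxazolidinone sets both diol centres, and through them C3 and C2 of the dihydrobenzofuran. The menthyloxy acetal sets lactone C4, and C4 relays to C3.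

Key step: step 18

Remark: the facial sense of the magnesium-catalysed anti-aldol in step 6 is assumed to be the one established for N-propionyl oxazolidinones (attack on the chelated enolate face remote from the 4-benzyl group).

Abbreviations used in names:
- A-aryl = (2R,3S)-2-[4-(benzyloxy)-3-methoxyphenyl]-3-[(tert-butyldimethylsilyloxy)methyl]-7-methoxy-2,3-dihydrobenzofuran-5-yl
- B-benzyl = 3-[(4S,5S)-4-(4-benzyloxy-3-methoxyphenyl)-2,2-dimethyl-1,3-dioxan-5-yl]-5-methoxy-4-[(4-methoxybenzyl)oxy]benzyl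
- PMB = 4-methoxybenzyl

**Route**

Step 1
Reactants: 1 methyl vanillate; 2 allyl bromide
Product: 3 methyl 4-(allyloxy)-3-methoxybenzoate
Conditions: K2CO3, acetone, reflux
Reagents that add atoms: none
Why: Williamson O-allylation of the phenoxide by SN2 on allyl bromide.

Step 2
Reactants: 3 methyl 4-(allyloxy)-3-methoxybenzoate
Product: 4 methyl 3-allyl-4-hydroxy-5-methoxybenzoate
Conditions: N,N-diethylaniline, 200 °C
Reagents that add atoms: none
Why: aromatic Claisen rearrangement ([3,3]-sigmatropic shift, then tautomerisation) delivers the allyl group to the only free ortho position.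

Step 3
Reactants: 4 methyl 3-allyl-4-hydroxy-5-methoxybenzoate
Product: 5 methyl 3-allyl-5-methoxy-4-[(4-methoxybenzyl)oxy]benzoate
Conditions: PMBCl, K2CO3, n-Bu4NI (cat.), DMF, 60 °C
Reagents that add atoms: 4-methoxybenzyl chloride, COc1ccc(CCl)cc1
Why: Williamson etherification of the hindered phenol; PMB is chosen because acid removes it in step 11 and hydrogenolysis removes it in step 22.

Step 4
Reactants: 5 methyl 3-allyl-5-methoxy-4-[(4-methoxybenzyl)oxy]benzoate
Product: 7 2-{3-methoxy-5-(methoxycarbonyl)-2-[(4-methoxybenzyl)oxy]phenyl}acetic acid, via arylacetaldehyde 6 (not isolated)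
Conditions: O3, CH2Cl2/MeOH, −78 °C; Me2S; then NaClO2, NaH2PO4, 2-methyl-2-butene, t-BuOH/H2O, 0 °C to rt
Reagents that add atoms: ozone, [O-][O+]=O; sodium chlorite, [Na+].[O-]Cl=O
Why: ozonolysis of the terminal alkene (much faster at −78 °C than attack on the deactivated benzoate ring or the anisyl ring) followed by Pinnick oxidation of the sensitive arylacetaldehyde without isolation.

Step 5
Reactants: 7 2-{3-methoxy-5-(methoxycarbonyl)-2-[(4-methoxybenzyl)oxy]phenyl}acetic acid; 8 (S)-4-benzyl-2-oxazolidinone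
Product: 10 methyl 3-{2-[(4S)-4-benzyl-2-oxooxazolidin-3-yl]-2-oxoethyl}-5-methoxy-4-[(4-methoxybenzyl)oxy]benzoate, via mixed pivalic anhydride 9 (not isolated)
Conditions: PivCl, Et3N, THF, −20 °C; then LiCl, 8, −20 °C to rt
Reagents that add atoms: none
Why: N-acylation of the oxazolidinone by the mixed pivalic anhydride under LiCl/Et3N activation, attack going to the less hindered arylacetyl carbonyl.

Step 6
Reactants: 10 methyl 3-{2-[(4S)-4-benzyl-2-oxooxazolidin-3-yl]-2-oxoethyl}-5-methoxy-4-[(4-methoxybenzyl)oxy]benzoate; 11 4-(benzyloxy)-3-methoxybenzaldehyde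
Product: 13 (4S)-4-benzyl-3-[(2R,3S)-3-(4-benzyloxy-3-methoxyphenyl)-3-hydroxy-2-{3-methoxy-5-(methoxycarbonyl)-2-[(4-methoxybenzyl)oxy]phenyl}propanoyl]oxazolidin-2-one, via silylated aldol adduct 12 (not isolated)
Conditions: MgCl2 (0.2 equiv), Et3N, TMSCl, EtOAc, 23 °C; then 1 M HCl/THF, 23 °C
Reagents that add atoms: none
Why: magnesium halide-catalysed anti-aldol reaction of an N-acyloxazolidinone (Evans-type auxiliary aldol), in which soft enolisation gives the chelated (Z)-magnesium enolate that adds to the aldehyde through a boat-like transition state on the face away from the auxiliary benzyl group, setting C2 (R) and C3 (S) anti, while silylation by TMSCl turns over the magnesium and blocks retro-aldol.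

Step 7
Reactants: 13 anti-aldol adduct
Product: 14 methyl 3-[(1S,2S)-1-(4-benzyloxy-3-methoxyphenyl)-1,3-dihydroxypropan-2-yl]-5-methoxy-4-[(4-methoxybenzyl)oxy]benzoate
Conditions: LiBH4, MeOH (1 equiv), THF, 0 °C
Reagents that add atoms: none
Why: reductive cleavage of the imide by LiBH4 (hydride attack on the exocyclic acyl group) releases the 1,3-diol and the auxiliary without touching the stereocentres, and the less electrophilic aryl methyl ester is kept at 0 °C.

Step 8
Reactants: 14 common diol ester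
Product: 15 methyl 3-[(4S,5S)-4-(4-benzyloxy-3-methoxyphenyl)-2,2-dimethyl-1,3-dioxan-5-yl]-5-methoxy-4-[(4-methoxybenzyl)oxy]benzoate
Conditions: 2,2-dimethoxypropane, PPTS (cat.), CH2Cl2, rt
Reagents that add atoms: 2,2-dimethoxypropane, COC(C)(C)OC
Why: acid-catalysed transketalisation gives the acetonide, favoured because the anti-diol places both aryl groups equatorial on the 1,3-dioxane.

Step 9
Reactants: 15 acetonide ester
Product: 16 {3-[(4S,5S)-4-(4-benzyloxy-3-methoxyphenyl)-2,2-dimethyl-1,3-dioxan-5-yl]-5-methoxy-4-[(4-methoxybenzyl)oxy]phenyl}methanol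
Conditions: LiAlH4, THF, 0 °C
Reagents that add atoms: none
Why: hydride reduction of the aryl methyl ester to the benzylic alcohol; acetonide and aryl ethers are inert to LiAlH4.

Step 10
Reactants: 16 benzylic alcohol
Product: 17 (4S,5S)-5-{5-(bromomethyl)-3-methoxy-2-[(4-methoxybenzyl)oxy]phenyl}-4-(4-benzyloxy-3-methoxyphenyl)-2,2-dimethyl-1,3-dioxane
Conditions: CBr4, PPh3, CH2Cl2, 0 °C; used at once
Reagents that add atoms: tetrabromomethane, BrC(Br)(Br)Br
Why: Appel reaction converts the primary benzylic alcohol into the bromide under near-neutral conditions that spare the acetonide.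

Step 11
Reactants: 14 common diol ester
Product: 19 methyl (2R,3S)-2-(4-benzyloxy-3-methoxyphenyl)-3-(hydroxymethyl)-7-methoxy-2,3-dihydrobenzofuran-5-carboxylate, via free phenol 18 (not isolated)
Conditions: TFA, anisole, CH2Cl2, 0 °C to rt; then K2CO3, MeOH, rt
Reagents that add atoms: none
Why: acid-mediated dehydrative cycloetherification (SN1), in which TFA cleaves the PMB aryl ether (cation trapped by anisole) and ionises the para-alkoxybenzylic carbinol, and 5-exo capture of the cation by the freed phenol anti to the C3 hydroxymethyl group should give the thermodynamically favoured trans ring with C2 (R), the C3 centre being untouched and the para ester keeping ring A from forming a quinone methide.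

Step 12
Reactants: 19 dihydrobenzofuran ester
Product: 20 [(2R,3S)-2-(4-benzyloxy-3-methoxyphenyl)-7-methoxy-2,3-dihydrobenzofuran-3,5-diyl]dimethanol
Conditions: LiAlH4, THF, 0 °C
Reagents that add atoms: none
Why: hydride reduction of the aryl ester to the benzylic alcohol.

Step 13
Reactants: 20 diol
Product: 21 (2R,3S)-2-(4-benzyloxy-3-methoxyphenyl)-3-(hydroxymethyl)-7-methoxy-2,3-dihydrobenzofuran-5-carbaldehyde
Conditions: activated MnO2, CH2Cl2, rt
Reagents that add atoms: none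
Why: MnO2 oxidises the benzylic alcohol chemoselectively and leaves the aliphatic primary alcohol alone.

Step 14
Reactants: 21 aldehyde
Product: 22 [(2R,3S)-2-(4-benzyloxy-3-methoxyphenyl)-5-(1,3-dithian-2-yl)-7-methoxy-2,3-dihydrobenzofuran-3-yl]methanol
Conditions: propane-1,3-dithiol, I2 (10 mol %), CH2Cl2, rt
Reagents that add atoms: propane-1,3-dithiol, SCCCS
Why: mild Lewis acid-catalysed dithioacetalisation of the aromatic aldehyde, too weak to open the benzylic C2–O bond of the dihydrofuran.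

Step 15
Reactants: 22 dithiane alcohol
Product: 23 2-(A-aryl)-1,3-dithiane
Conditions: TBSCl, imidazole, DMF, rt
Reagents that add atoms: tert-butyldimethylsilyl chloride, CC(C)(C)[Si](C)(C)Cl
Why: silylation of the primary alcohol removes the only acidic proton other than the dithiane C–H before the carbanion chemistry.

Step 16
Reactants: 24 furfural
Product: 25 5-hydroxy-2(5H)-furanone
Conditions: O2, rose bengal (cat.), visible light, MeOH, rt
Reagents that add atoms: dioxygen, O=O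
Why: dye-sensitised photooxygenation, a [4+2] cycloaddition of singlet oxygen to the furan followed by methanolytic fragmentation of the endoperoxide with loss of the formyl carbon.

Step 17
Reactants: 25 5-hydroxy-2(5H)-furanone; 26 (+)-menthol
Product: 27 (5S)-5-[(1S,2R,5S)-menthyloxy]-2(5H)-furanone
Conditions: camphorsulfonic acid (cat.), toluene, reflux (Dean–Stark); crystallisation from petroleum ether
Reagents that add atoms: none
Why: acid-catalysed acetalisation, in which the two C5 epimers interconvert under acid and the (5S) diastereomer of the (+)-menthol series should crystallise selectively (crystallisation-induced diastereomer transformation).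

Step 18
Reactants: 23 2-(A-aryl)-1,3-dithiane; 27 (5S)-5-menthyloxy-2(5H)-furanone; 17 fragment B bromide
Product: 30 (3S,4S,5S)-3-(B-benzyl)-4-[2-(A-aryl)-1,3-dithian-2-yl]-5-[(1S,2R,5S)-menthyloxy]dihydrofuran-2(3H)-one, via 2-lithio-1,3-dithiane 28 (not isolated), via lithium enolate 29 (not isolated)
Conditions: n-BuLi, THF, −78 to −20 °C; 27, −78 °C; then 17, HMPA, −78 °C to rt
Reagents that add atoms: none
Why: n-BuLi removes the dithiane C2–H of 23, the soft aryl-stabilised carbanion 28 adds 1,4 to butenolide 27 at C4 (Michael addition) to give lithium enolate 29, and 29 is C-alkylated at C3 by benzylic bromide 17 (SN2) in the same flask. The closest known reaction type is the tandem conjugate addition–enolate alkylation of 5-alkoxy-2(5H)-furanones with lithiated 2-aryl-1,3-dithianes and benzylic bromides, as used for dibenzylbutyrolactone lignans. No ring is closed in this step. The new centre C4 is controlled by the acetal centre C5, whose menthyloxy group shields the syn face so that the carbanion enters anti (4,5-trans), and the new centre C3 is controlled by the bulky dithianyl group on C4, so that the bromide enters anti to it (3,4-trans), giving (3S,4S,5S). The step needs 1,4- over 1,2-addition and C-alkylation ahead of proton transfer or O-alkylation, which the delocalised dithianyl anion at −78 °C and the reactive benzylic bromide with HMPA should secure. The six stereocentres already present in 23 and 17 are remote from the reacting atoms and carry no proton that the base removes at −78 °C.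

Step 19
Reactants: 30 tandem adduct
Product: 31 (3S,4S,5S)-3-(B-benzyl)-4-(A-arylmethyl)-5-[(1S,2R,5S)-menthyloxy]dihydrofuran-2(3H)-one
Conditions: NiCl2·6H2O, NaBH4, MeOH/THF, 0 °C to rt
Reagents that add atoms: none
Why: nickel boride desulfurisation (reductive hydrogenolysis of both C–S bonds) turns the dithiane carbon into the benzylic CH2 under conditions mild enough to spare benzyl ethers, the silyl ether and the lactone acetal.

Step 20
Reactants: 31 desulfurised lactone acetal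
Product: 34 (3S,4S)-3-(B-benzyl)-4-(A-arylmethyl)dihydrofuran-2(3H)-one, via aldehyde carboxylate 32 (not isolated), via hydroxy carboxylate 33 (not isolated)
Conditions: KOH, NaBH4, EtOH/H2O, rt; then 1 M HCl to pH 2, 0 °C to rt, short contact
Reagents that add atoms: none
Why: saponification opens the lactone acetal to the aldehyde carboxylate with loss of menthol, NaBH4 reduces the aldehyde faster than C4 can epimerise, and acidification relactonises the γ-hydroxy acid (hydrolysis–reduction–lactonisation), so both ring stereocentres are kept.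

Step 21
Reactants: 34 protected lactone
Product: 35 (3S,4S)-4-{[(2R,3S)-2-(4-benzyloxy-3-methoxyphenyl)-3-(hydroxymethyl)-7-methoxy-2,3-dihydrobenzofuran-5-yl]methyl}-3-{3-[(1S,2S)-1-(4-benzyloxy-3-methoxyphenyl)-1,3-dihydroxypropan-2-yl]-5-methoxy-4-[(4-methoxybenzyl)oxy]benzyl}dihydrofuran-2(3H)-one
Conditions: AcOH/THF/H2O (3:1:1), 40 °C
Reagents that add atoms: none
Why: mild acid hydrolysis of the acetonide and the primary TBS ether, run while the ring B phenol is still a PMB ether so that the freed benzylic carbinol cannot close a second dihydrobenzofuran.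

Step 22
Reactants: 35 triol tris(aryl ether)
Product: 36 target, (3S,4S)-3-{3-[(1S,2S)-1,3-dihydroxy-1-(4-hydroxy-3-methoxyphenyl)propan-2-yl]-4-hydroxy-5-methoxybenzyl}-4-{[(2R,3S)-2-(4-hydroxy-3-methoxyphenyl)-3-(hydroxymethyl)-7-methoxy-2,3-dihydrobenzofuran-5-yl]methyl}dihydrofuran-2(3H)-one
Conditions: H2 (1 atm), Pd/C, EtOAc/EtOH, rt
Reagents that add atoms: none
Why: catalytic hydrogenolysis of the two aryl benzyl ethers and the aryl PMB ether under neutral conditions, where the benzylic alcohol and the benzylic C2–O bond of the dihydrofuran react much more slowly.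

**Compound list**

1 | methyl vanillate (methyl 4-hydroxy-3-methoxybenzoate) | COC(=O)c1ccc(O)c(OC)c1 | starting material
2 | allyl bromide | C=CCBr | starting material
3 | methyl 4-(allyloxy)-3-methoxybenzoate | COC(=O)c1ccc(OCC=C)c(OC)c1 | intermediate
4 | methyl 3-allyl-4-hydroxy-5-methoxybenzoate | COC(=O)c1cc(CC=C)c(O)c(OC)c1 | intermediate
5 | methyl 3-allyl-5-methoxy-4-[(4-methoxybenzyl)oxy]benzoate | COC(=O)c1cc(CC=C)c(OCc2ccc(OC)cc2)c(OC)c1 | intermediate
6 | methyl 3-methoxy-4-[(4-methoxybenzyl)oxy]-5-(2-oxoethyl)benzoate (arylacetaldehyde, not isolated) | COC(=O)c1cc(CC=O)c(OCc2ccc(OC)cc2)c(OC)c1 | intermediate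
7 | 2-{3-methoxy-5-(methoxycarbonyl)-2-[(4-methoxybenzyl)oxy]phenyl}acetic acid | COC(=O)c1cc(CC(=O)O)c(OCc2ccc(OC)cc2)c(OC)c1 | intermediate
8 | (S)-4-benzyl-2-oxazolidinone | O=C1N[C@@H](Cc2ccccc2)CO1 | starting material
9 | mixed pivalic anhydride of 7 (not isolated) | COC(=O)c1cc(CC(=O)OC(=O)C(C)(C)C)c(OCc2ccc(OC)cc2)c(OC)c1 | intermediate
10 | methyl 3-{2-[(4S)-4-benzyl-2-oxooxazolidin-3-yl]-2-oxoethyl}-5-methoxy-4-[(4-methoxybenzyl)oxy]benzoate | COC(=O)c1cc(CC(=O)N2[C@@H](Cc3ccccc3)COC2=O)c(OCc2ccc(OC)cc2)c(OC)c1 | intermediate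
11 | 4-(benzyloxy)-3-methoxybenzaldehyde | COc1cc(C=O)ccc1OCc1ccccc1 | starting material
12 | trimethylsilyl ether of 13 (not isolated) | COc1cc([C@@H](O[Si](C)(C)C)[C@H](C(=O)N2[C@@H](Cc3ccccc3)COC2=O)c2cc(C(=O)OC)cc(OC)c2OCc2ccc(OC)cc2)ccc1OCc1ccccc1 | intermediate
13 | (4S)-4-benzyl-3-[(2R,3S)-3-(4-benzyloxy-3-methoxyphenyl)-3-hydroxy-2-{3-methoxy-5-(methoxycarbonyl)-2-[(4-methoxybenzyl)oxy]phenyl}propanoyl]oxazolidin-2-one | COc1cc([C@@H](O)[C@H](C(=O)N2[C@@H](Cc3ccccc3)COC2=O)c2cc(C(=O)OC)cc(OC)c2OCc2ccc(OC)cc2)ccc1OCc1ccccc1 | intermediate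
14 | methyl 3-[(1S,2S)-1-(4-benzyloxy-3-methoxyphenyl)-1,3-dihydroxypropan-2-yl]-5-methoxy-4-[(4-methoxybenzyl)oxy]benzoate | COc1cc([C@@H](O)[C@H](CO)c2cc(C(=O)OC)cc(OC)c2OCc2ccc(OC)cc2)ccc1OCc1ccccc1 | intermediate
15 | methyl 3-[(4S,5S)-4-(4-benzyloxy-3-methoxyphenyl)-2,2-dimethyl-1,3-dioxan-5-yl]-5-methoxy-4-[(4-methoxybenzyl)oxy]benzoate | COc1cc([C@H]2OC(C)(C)OC[C@@H]2c2cc(C(=O)OC)cc(OC)c2OCc2ccc(OC)cc2)ccc1OCc1ccccc1 | intermediate
16 | {3-[(4S,5S)-4-(4-benzyloxy-3-methoxyphenyl)-2,2-dimethyl-1,3-dioxan-5-yl]-5-methoxy-4-[(4-methoxybenzyl)oxy]phenyl}methanol | COc1cc([C@H]2OC(C)(C)OC[C@@H]2c2cc(CO)cc(OC)c2OCc2ccc(OC)cc2)ccc1OCc1ccccc1 | intermediate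
17 | (4S,5S)-5-{5-(bromomethyl)-3-methoxy-2-[(4-methoxybenzyl)oxy]phenyl}-4-(4-benzyloxy-3-methoxyphenyl)-2,2-dimethyl-1,3-dioxane (fragment B) | COc1cc([C@H]2OC(C)(C)OC[C@@H]2c2cc(CBr)cc(OC)c2OCc2ccc(OC)cc2)ccc1OCc1ccccc1 | intermediate
18 | methyl 3-[(1S,2S)-1-(4-benzyloxy-3-methoxyphenyl)-1,3-dihydroxypropan-2-yl]-4-hydroxy-5-methoxybenzoate (not isolated) | COc1cc([C@@H](O)[C@H](CO)c2cc(C(=O)OC)cc(OC)c2O)ccc1OCc1ccccc1 | intermediate
19 | methyl (2R,3S)-2-(4-benzyloxy-3-methoxyphenyl)-3-(hydroxymethyl)-7-methoxy-2,3-dihydrobenzofuran-5-carboxylate | COC(=O)c1cc(OC)c2c(c1)[C@@H](CO)[C@H](c1ccc(OCc3ccccc3)c(OC)c1)O2 | intermediate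
20 | [(2R,3S)-2-(4-benzyloxy-3-methoxyphenyl)-7-methoxy-2,3-dihydrobenzofuran-3,5-diyl]dimethanol | OCc1cc(OC)c2c(c1)[C@@H](CO)[C@H](c1ccc(OCc3ccccc3)c(OC)c1)O2 | intermediate
21 | (2R,3S)-2-(4-benzyloxy-3-methoxyphenyl)-3-(hydroxymethyl)-7-methoxy-2,3-dihydrobenzofuran-5-carbaldehyde | O=Cc1cc(OC)c2c(c1)[C@@H](CO)[C@H](c1ccc(OCc3ccccc3)c(OC)c1)O2 | intermediate
22 | [(2R,3S)-2-(4-benzyloxy-3-methoxyphenyl)-5-(1,3-dithian-2-yl)-7-methoxy-2,3-dihydrobenzofuran-3-yl]methanol | S1CCCSC1c1cc(OC)c2c(c1)[C@@H](CO)[C@H](c1ccc(OCc3ccccc3)c(OC)c1)O2 | intermediate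
23 | 2-(A-aryl)-1,3-dithiane, the tert-butyldimethylsilyl ether of 22 (fragment A) | S1CCCSC1c1cc(OC)c2c(c1)[C@@H](CO[Si](C)(C)C(C)(C)C)[C@H](c1ccc(OCc3ccccc3)c(OC)c1)O2 | intermediate
24 | furfural | O=Cc1ccco1 | starting material
25 | 5-hydroxy-2(5H)-furanone | O=C1C=CC(O)O1 | intermediate
26 | (+)-menthol, (1S,2R,5S)-2-isopropyl-5-methylcyclohexanol | CC(C)[C@H]1CC[C@H](C)C[C@@H]1O | starting material
27 | (5S)-5-[(1S,2R,5S)-menthyloxy]-2(5H)-furanone | O=C1C=C[C@@H](O[C@H]2C[C@@H](C)CC[C@@H]2C(C)C)O1 | intermediate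
28 | 2-lithio derivative of 23 (not isolated) | [Li]C1(SCCCS1)c1cc(OC)c2c(c1)[C@@H](CO[Si](C)(C)C(C)(C)C)[C@H](c1ccc(OCc3ccccc3)c(OC)c1)O2 | intermediate
29 | lithium enolate of the Michael adduct, 4,5-trans (not isolated) | [Li]OC1=C[C@H](C2(SCCCS2)c2cc(OC)c3c(c2)[C@@H](CO[Si](C)(C)C(C)(C)C)[C@H](c2ccc(OCc4ccccc4)c(OC)c2)O3)[C@@H](O[C@H]2C[C@@H](C)CC[C@@H]2C(C)C)O1 | intermediate
30 | (3S,4S,5S)-3-(B-benzyl)-4-[2-(A-aryl)-1,3-dithian-2-yl]-5-[(1S,2R,5S)-menthyloxy]dihydrofuran-2(3H)-one | COc1cc([C@H]2OC(C)(C)OC[C@@H]2c2cc(C[C@@H]3C(=O)O[C@H](O[C@H]4C[C@@H](C)CC[C@@H]4C(C)C)[C@H]3C3(SCCCS3)c3cc(OC)c4c(c3)[C@@H](CO[Si](C)(C)C(C)(C)C)[C@H](c3ccc(OCc5ccccc5)c(OC)c3)O4)cc(OC)c2OCc2ccc(OC)cc2)ccc1OCc1ccccc1 | intermediate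
31 | (3S,4S,5S)-3-(B-benzyl)-4-(A-arylmethyl)-5-[(1S,2R,5S)-menthyloxy]dihydrofuran-2(3H)-one | COc1cc([C@H]2OC(C)(C)OC[C@@H]2c2cc(C[C@@H]3C(=O)O[C@H](O[C@H]4C[C@@H](C)CC[C@@H]4C(C)C)[C@H]3Cc3cc(OC)c4c(c3)[C@@H](CO[Si](C)(C)C(C)(C)C)[C@H](c3ccc(OCc5ccccc5)c(OC)c3)O4)cc(OC)c2OCc2ccc(OC)cc2)ccc1OCc1ccccc1 | intermediate
32 | potassium (2S,3S)-2-(B-benzyl)-3-(A-arylmethyl)-4-oxobutanoate (not isolated) | COc1cc([C@H]2OC(C)(C)OC[C@@H]2c2cc(C[C@H](C(=O)[O-])[C@@H](C=O)Cc3cc(OC)c4c(c3)[C@@H](CO[Si](C)(C)C(C)(C)C)[C@H](c3ccc(OCc5ccccc5)c(OC)c3)O4)cc(OC)c2OCc2ccc(OC)cc2)ccc1OCc1ccccc1.[K+] | intermediate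
33 | potassium (2S,3S)-2-(B-benzyl)-3-(A-arylmethyl)-4-hydroxybutanoate (not isolated) | COc1cc([C@H]2OC(C)(C)OC[C@@H]2c2cc(C[C@H](C(=O)[O-])[C@@H](CO)Cc3cc(OC)c4c(c3)[C@@H](CO[Si](C)(C)C(C)(C)C)[C@H](c3ccc(OCc5ccccc5)c(OC)c3)O4)cc(OC)c2OCc2ccc(OC)cc2)ccc1OCc1ccccc1.[K+] | intermediate
34 | (3S,4S)-3-(B-benzyl)-4-(A-arylmethyl)dihydrofuran-2(3H)-one | COc1cc([C@H]2OC(C)(C)OC[C@@H]2c2cc(C[C@@H]3C(=O)OC[C@H]3Cc3cc(OC)c4c(c3)[C@@H](CO[Si](C)(C)C(C)(C)C)[C@H](c3ccc(OCc5ccccc5)c(OC)c3)O4)cc(OC)c2OCc2ccc(OC)cc2)ccc1OCc1ccccc1 | intermediate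
35 | (3S,4S)-4-{[(2R,3S)-2-(4-benzyloxy-3-methoxyphenyl)-3-(hydroxymethyl)-7-methoxy-2,3-dihydrobenzofuran-5-yl]methyl}-3-{3-[(1S,2S)-1-(4-benzyloxy-3-methoxyphenyl)-1,3-dihydroxypropan-2-yl]-5-methoxy-4-[(4-methoxybenzyl)oxy]benzyl}dihydrofuran-2(3H)-one | COc1cc([C@@H](O)[C@H](CO)c2cc(C[C@@H]3C(=O)OC[C@H]3Cc3cc(OC)c4c(c3)[C@@H](CO)[C@H](c3ccc(OCc5ccccc5)c(OC)c3)O4)cc(OC)c2OCc2ccc(OC)cc2)ccc1OCc1ccccc1 | intermediate
36 | (3S,4S)-3-{3-[(1S,2S)-1,3-dihydroxy-1-(4-hydroxy-3-methoxyphenyl)propan-2-yl]-4-hydroxy-5-methoxybenzyl}-4-{[(2R,3S)-2-(4-hydroxy-3-methoxyphenyl)-3-(hydroxymethyl)-7-methoxy-2,3-dihydrobenzofuran-5-yl]methyl}dihydrofuran-2(3H)-one (CNP0186558.3) | COc1cc([C@@H](O)[C@H](CO)c2cc(C[C@@H]3C(=O)OC[C@H]3Cc3cc(OC)c4c(c3)[C@@H](CO)[C@H](c3ccc(O)c(OC)c3)O4)cc(OC)c2O)ccc1O | target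

**Step count and risks**

Total step count: 22. Longest linear sequence: 17 steps (steps 1–7, 11–15, 18–22).

The three steps most likely to fail:

1. Step 18. After the conjugate addition the lithium enolate may be quenched by proton transfer or stay unalkylated, because the bulky, easily ionised bromide reacts too slowly or decomposes in the strongly basic medium. The fallback sets out from 23 and 27 and comes back at 34. The conjugate addition is run alone (n-BuLi, THF, −78 °C; NH4Cl quench) to give the Michael adduct (4S,5S)-4-[2-(A-aryl)-1,3-dithian-2-yl]-5-[(1S,2R,5S)-menthyloxy]dihydrofuran-2(3H)-one F1. NiCl2·6H2O/NaBH4 then gives the desulfurised lactone acetal (4S,5S)-4-(A-arylmethyl)-5-[(1S,2R,5S)-menthyloxy]dihydrofuran-2(3H)-one F2, and KOH/NaBH4 followed by HCl gives the simple lactone (4S)-4-(A-arylmethyl)dihydrofuran-2(3H)-one F3. Its lithium enolate (LDA, THF/HMPA, −78 °C) is alkylated with 17 anti to the C4 substituent, the classical trans-selective alkylation of β-benzyl-γ-butyrolactones, which gives 34 directly.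

2. Step 6. The acidic arylacetyl imide may give poor anti/syn control, or the adduct may revert by retro-aldol under the amine and Lewis acid. The fallback sets out from 7 and comes back at 14. Acid 7 is attached to 4-benzyl-2-oxazolidinone (whichever enantiomer leads to the 2R,3S adduct F5 in the boron/Et2AlCl aldol below; PivCl, Et3N, LiCl) to give methyl 3-[2-(4-benzyl-2-oxooxazolidin-3-yl)-2-oxoethyl]-5-methoxy-4-[(4-methoxybenzyl)oxy]benzoate F4. Its dibutylboron (Z)-enolate (Bu2BOTf, i-Pr2NEt, CH2Cl2, −78 °C) is added to 11 precomplexed with Et2AlCl, so that the aldol runs through an open transition state on the enolate face selected by the auxiliary. This should give the anti adduct 4-benzyl-3-[(2R,3S)-3-(4-benzyloxy-3-methoxyphenyl)-3-hydroxy-2-{3-methoxy-5-(methoxycarbonyl)-2-[(4-methoxybenzyl)oxy]phenyl}propanoyl]oxazolidin-2-one F5, and LiBH4 reduction returns to 14.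

3. Step 11. The benzylic cation may lose the neighbouring proton (stilbene formation, loss of the C3 centre), be captured by the scavenger, or the acid may start to cleave the benzyl ether. The fallback sets out from 14 and comes back at 19. Hydrogenolysis (H2, Pd/C, EtOAc) removes both the benzyl and the PMB ether to give methyl 3-[(1S,2S)-1,3-dihydroxy-1-(4-hydroxy-3-methoxyphenyl)propan-2-yl]-4-hydroxy-5-methoxybenzoate F6. With the para-hydroxyl free, the carbinol ionises under weak acid (PPTS, CH2Cl2, rt) through a para-quinone methide, which the ortho-phenol captures to give the trans product methyl (2R,3S)-2-(4-hydroxy-3-methoxyphenyl)-3-(hydroxymethyl)-7-methoxy-2,3-dihydrobenzofuran-5-carboxylate F7. Selective phenol benzylation (BnBr, K2CO3, acetone) returns to 19.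

Further compounds
F1 | step 18 | (4S,5S)-4-[2-(A-aryl)-1,3-dithian-2-yl]-5-[(1S,2R,5S)-menthyloxy]dihydrofuran-2(3H)-one | O=C1C[C@H](C2(SCCCS2)c2cc(OC)c3c(c2)[C@@H](CO[Si](C)(C)C(C)(C)C)[C@H](c2ccc(OCc4ccccc4)c(OC)c2)O3)[C@@H](O[C@H]2C[C@@H](C)CC[C@@H]2C(C)C)O1
F2 | step 18 | (4S,5S)-4-(A-arylmethyl)-5-[(1S,2R,5S)-menthyloxy]dihydrofuran-2(3H)-one | O=C1C[C@H](Cc2cc(OC)c3c(c2)[C@@H](CO[Si](C)(C)C(C)(C)C)[C@H](c2ccc(OCc4ccccc4)c(OC)c2)O3)[C@@H](O[C@H]2C[C@@H](C)CC[C@@H]2C(C)C)O1
F3 | step 18 | (4S)-4-(A-arylmethyl)dihydrofuran-2(3H)-one | O=C1C[C@H](Cc2cc(OC)c3c(c2)[C@@H](CO[Si](C)(C)C(C)(C)C)[C@H](c2ccc(OCc4ccccc4)c(OC)c2)O3)CO1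
F4 | step 6 | methyl 3-[2-(4-benzyl-2-oxooxazolidin-3-yl)-2-oxoethyl]-5-methoxy-4-[(4-methoxybenzyl)oxy]benzoate (one enantiomer; auxiliary stereochemistry not shown here or in F5) | COC(=O)c1cc(CC(=O)N2C(Cc3ccccc3)COC2=O)c(OCc2ccc(OC)cc2)c(OC)c1
F5 | step 6 | 4-benzyl-3-[(2R,3S)-3-(4-benzyloxy-3-methoxyphenyl)-3-hydroxy-2-{3-methoxy-5-(methoxycarbonyl)-2-[(4-methoxybenzyl)oxy]phenyl}propanoyl]oxazolidin-2-one | COc1cc([C@@H](O)[C@H](C(=O)N2C(Cc3ccccc3)COC2=O)c2cc(C(=O)OC)cc(OC)c2OCc2ccc(OC)cc2)ccc1OCc1ccccc1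
F6 | step 11 | methyl 3-[(1S,2S)-1,3-dihydroxy-1-(4-hydroxy-3-methoxyphenyl)propan-2-yl]-4-hydroxy-5-methoxybenzoate | COc1cc([C@@H](O)[C@H](CO)c2cc(C(=O)OC)cc(OC)c2O)ccc1O
F7 | step 11 | methyl (2R,3S)-2-(4-hydroxy-3-methoxyphenyl)-3-(hydroxymethyl)-7-methoxy-2,3-dihydrobenzofuran-5-carboxylate | COC(=O)c1cc(OC)c2c(c1)[C@@H](CO)[C@H](c1ccc(O)c(OC)c1)O2
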